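**Strategy.** Ring A is disconnected across C1–C10 and C2–C3, so that a vinylphosphonium two-carbon linchpin (C1–C2) is stitched in one operation between C10, the α-carbon of a ring-B ketone (C9), and the aldehyde carbon C3 on quaternary C4. The step exploits the 1,4-relationship of the quaternary carbons C4 and C10 across ring A: C4 makes the C3 aldehyde non-enolisable, and the C9 carbonyl makes C10 a planar enolate, so both C10 epimers converge and C5 alone dictates the trans ring fusion. The precursor is a monocyclic 2-methylcyclohexanone carrying a C(CH3)(CO2Me)(CHO) group at C5; the C9 carbonyl later brings in the side chain and, transposed to C8, the exocyclic methylene.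

Key step: step 9

Remark on the chemistry: labdane numbering is used for all intermediates (C18 is the 4α carbon); β is the face of the C10 methyl group in the final decalin, α the opposite face.
Assumption: 2-methylcyclohex-2-en-1-one, racemic methyl 3-hydroxy-2-methylpropanoate, (S)-methyl hydrogen 3-methylglutarate and vinyltriphenylphosphonium bromide are taken as bought.

**Route**

Step 1
Reactants: 1 2-methylcyclohex-2-en-1-one
Product: 2 (S)-2-methylcyclohex-2-en-1-ol
Conditions: (R)-Me-CBS catalyst [(R)-1-methyl-3,3-diphenyltetrahydro-1H,3H-pyrrolo[1,2-c][1,3,2]oxazaborole, 10 mol%], BH3·SMe2, THF, −20 °C; MeOH quench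
Reagents that add atoms: none
Why: Corey–Bakshi–Shibata reduction, in which the α-methylvinyl side of the six-membered enone acts as the large group, should deliver hydride to one carbonyl face and give the (S)-carbinol that later fixes C5.

Step 2
Reactants: 3 methyl 3-hydroxy-2-methylpropanoate (racemic)
Product: 4 methyl 2-methyl-3-[(triethylsilyl)oxy]propanoate (racemic)
Conditions: Et3SiCl, imidazole, CH2Cl2, 0 °C → rt
Reagents that add atoms: chlorotriethylsilane, CC[Si](Cl)(CC)CC
Why: Standard silylation gives a bulky, weakly chelating and poorly leaving β-oxygen group for the later ester enolisation.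

Step 3
Reactants: 4 methyl 2-methyl-3-[(triethylsilyl)oxy]propanoate
Product: 5 2-methyl-3-[(triethylsilyl)oxy]propanoic acid (racemic)
Conditions: LiOH, THF/H2O, 0 °C; citric acid to pH 5
Reagents that add atoms: lithium hydroxide, [Li+].[OH-]
Why: Saponification of an unhindered methyl ester should proceed under cold hydroxide that the triethylsilyl ether tolerates.

Step 4
Reactants: 2 (S)-2-methylcyclohex-2-en-1-ol; 5 2-methyl-3-[(triethylsilyl)oxy]propanoic acid
Product: 6 (1S)-2-methylcyclohex-2-en-1-yl 2-methyl-3-[(triethylsilyl)oxy]propanoate (both epimers at the acyl α-carbon)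
Conditions: DCC, 4-(dimethylamino)pyridine (cat.), CH2Cl2, 0 °C → rt
Reagents that add atoms: none
Why: Steglich esterification acylates the secondary allylic alcohol without touching the carbinol stereocentre; the acyl α-centre is erased in the next step.

Step 5
Reactants: 6 (1S)-2-methylcyclohex-2-en-1-yl 2-methyl-3-[(triethylsilyl)oxy]propanoate
Product: 10 (2S)-3-hydroxy-2-methyl-2-[(1R)-2-methylcyclohex-2-en-1-yl]propanoic acid, via lithium enolate 7 (not isolated), via silyl ketene acetal 8 (not isolated), via trimethylsilyl ester 9 (not isolated)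
Conditions: LiN(iPr)2 (LDA) added to 6 and Me3SiCl/Et3N in THF, −78 °C; −78 → 65 °C; then 1 M HCl, THF, rt
Reagents that add atoms: none
Why: Ireland–Claisen rearrangement: kinetic enolisation should place the larger CH2OSiEt3 group cis to the allylic oxygen, and the cyclohexenyl ketene acetal is expected to react through the boat-like array, so suprafacial transfer from the (S)-carbinol should set C5 (H α) and quaternary C4 with CH2OH as future C3, CH3 as future C19 and CO2H as future C18.

Step 6
Reactants: 10 (2S)-3-hydroxy-2-methyl-2-[(1R)-2-methylcyclohex-2-en-1-yl]propanoic acid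
Product: 11 methyl (2S)-3-hydroxy-2-methyl-2-[(1R)-2-methylcyclohex-2-en-1-yl]propanoate
Conditions: Me3SiCHN2, MeOH/toluene, 0 °C
Reagents that add atoms: trimethylsilyldiazomethane, C[Si](C)(C)C=[N+]=[N-]
Why: Diazoalkane O-methylation esterifies the hindered quaternary acid under neutral conditions that leave the β-hydroxy group and alkene alone.

Step 7
Reactants: 11 methyl (2S)-3-hydroxy-2-methyl-2-[(1R)-2-methylcyclohex-2-en-1-yl]propanoate
Product: 13 methyl (2S)-3-hydroxy-2-[(1R,2R,3R)-3-hydroxy-2-methylcyclohexyl]-2-methylpropanoate, via C9 alkylborane 12 (not isolated)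
Conditions: BH3·THF, THF, 0 °C → rt; then NaOH, H2O2, 0 °C
Reagents that add atoms: hydrogen peroxide, OO
Why: Hydroboration–oxidation puts boron on the less substituted C9 anti to the bulky C5 substituent; the C9 and C10 configurations formed here are not needed later.

Step 8
Reactants: 13 methyl (2S)-3-hydroxy-2-[(1R,2R,3R)-3-hydroxy-2-methylcyclohexyl]-2-methylpropanoate
Product: 14 methyl (2S)-2-methyl-2-[(1R,2R)-2-methyl-3-oxocyclohexyl]-3-oxopropanoate
Conditions: Dess–Martin periodinane, NaHCO3, CH2Cl2, 0 °C → rt
Reagents that add atoms: none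
Why: Dess–Martin oxidation of both alcohols should give the C9 ketone and the C3 aldehyde, which cannot enolise because C4 is quaternary.

Step 9
Reactants: 14 methyl (2S)-2-methyl-2-[(1R,2R)-2-methyl-3-oxocyclohexyl]-3-oxopropanoate; 15 vinyltriphenylphosphonium bromide
Product: 18 methyl (1R,4aS,8aR)-1,4a-dimethyl-5-oxo-1,4,4a,5,6,7,8,8a-octahydronaphthalene-1-carboxylate, via sodium enolate 16 (not isolated), via phosphonium ylide 17 (not isolated)
Conditions: NaH (1.05 equiv), THF/DMF, 0 °C → rt; then 15, 0 → 50 °C
Reagents that add atoms: none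
Why: Deprotonation gives the more substituted C9–C10 sodium enolate 16, which adds in Michael fashion to the vinylphosphonium salt and forms C1–C10 and ylide 17; the non-stabilised ylide then closes ring A on the neopentyl aldehyde by a 6-exo-trig intramolecular Wittig reaction, forming C2=C3. The closest known reaction type is the Schweizer annulation (enolate addition to vinyltriphenylphosphonium bromide followed by intramolecular Wittig olefination). The only new stereocentre, quaternary C10, is controlled by C5: C1 should enter anti to the bulky C5 substituent, so C1 and C4 are trans and the ring fusion is trans, while both C10 epimers of 14 converge through the planar enolate. The step needs C10 over C8 regioselectivity, which thermodynamic enolate formation should secure, helped by the fact that only the C10 adduct can close a six-membered ring irreversibly. It also needs the ylide to choose the aldehyde over the ketone and the hindered ester, which the far higher reactivity of the non-enolisable aldehyde should secure.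

Step 10
Reactants: 18 methyl (1R,4aS,8aR)-1,4a-dimethyl-5-oxo-1,4,4a,5,6,7,8,8a-octahydronaphthalene-1-carboxylate
Product: 19 methyl (1R,4aS,8aR)-1,4a-dimethyl-5-oxodecahydronaphthalene-1-carboxylate
Conditions: H2 (1 atm), Pd on carbon, EtOAc, rt
Reagents that add atoms: none
Why: Catalytic hydrogenation saturates the only C=C bond (C2=C3) and creates no stereocentre; ketone and ester are inert.

Step 11
Reactants: 19 methyl (1R,4aS,8aR)-1,4a-dimethyl-5-oxodecahydronaphthalene-1-carboxylate
Product: 21 methyl (1R,4aS,8aR)-1,4a-dimethyl-5-{[(trifluoromethyl)sulfonyl]oxy}-1,2,3,4,4a,7,8,8a-octahydronaphthalene-1-carboxylate, via potassium enolate 20 (not isolated)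
Conditions: KN(SiMe3)2 (KHMDS), THF, −78 °C; then PhNTf2, −78 → 0 °C
Reagents that add atoms: N-phenylbis(trifluoromethanesulfonimide), O=S(=O)(N(c1ccccc1)S(=O)(=O)C(F)(F)F)C(F)(F)F
Why: Enol triflate formation is regiospecific because C10 is quaternary and only C8 can enolise; the quaternary ester has no α-hydrogen.

Step 12
Reactants: 22 (S)-5-methoxy-3-methyl-5-oxopentanoic acid [(S)-methyl hydrogen 3-methylglutarate]
Product: 23 methyl (S)-5-hydroxy-3-methylpentanoate
Conditions: BH3·SMe2, THF, 0 °C → rt; MeOH quench; used directly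
Reagents that add atoms: none
Why: Borane reduces the carboxylic acid chemoselectively in the presence of the methyl ester and does not touch the C13 stereocentre.

Step 13
Reactants: 23 methyl (S)-5-hydroxy-3-methylpentanoate
Product: 24 methyl (R)-5-iodo-3-methylpentanoate
Conditions: I2, PPh3, imidazole, CH2Cl2, 0 °C → rt
Reagents that add atoms: iodine, II
Why: Appel-type iodination of the primary alcohol; the descriptor changes only because iodine raises the priority of that branch.

Step 14
Reactants: 21 enol triflate; 24 methyl (R)-5-iodo-3-methylpentanoate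
Product: 26 dimethyl (13S)-17-norlabd-8-ene-15,18-dioate [methyl (1R,4aS,8aR)-5-[(3S)-5-methoxy-3-methyl-5-oxopentyl]-1,4a-dimethyl-1,2,3,4,4a,7,8,8a-octahydronaphthalene-1-carboxylate], via alkylzinc iodide 25 (not isolated)
Conditions: 24, Zn dust, LiCl, THF, 40 °C; then 21, PdCl2(dppf) [dppf = 1,1'-bis(diphenylphosphino)ferrocene, 5 mol%], THF/NMP, 60 °C
Reagents that add atoms: none
Why: Negishi sp3–sp2 cross-coupling of an ester-tolerant primary alkylzinc with the alkenyl triflate forms the C9–C11 bond and leaves the C8=C9 alkene for the next step.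

Step 15
Reactants: 26 dimethyl (13S)-17-norlabd-8-ene-15,18-dioate
Product: 28 dimethyl (13S)-8α-hydroxy-17-norlabdane-15,18-dioate, via C8 alkylborane 27 (not isolated)
Conditions: BH3·SMe2, THF, 0 °C → rt; then Me3NO·2H2O, THF, 65 °C
Reagents that add atoms: trimethylamine N-oxide, C[N+](C)(C)[O-]
Why: Hydroboration–oxidation should add from the α face, anti to the axial C10 methyl, placing boron on C8 and hydrogen on C9 (9α-H, side chain β); the esters are reduced much more slowly.

Step 16
Reactants: 28 dimethyl (13S)-8α-hydroxy-17-norlabdane-15,18-dioate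
Product: 29 dimethyl (13S)-8-oxo-17-norlabdane-15,18-dioate
Conditions: Dess–Martin periodinane, NaHCO3, CH2Cl2, rt
Reagents that add atoms: none
Why: Dess–Martin oxidation gives the C8 ketone; the equatorial C9 side chain is also the thermodynamic configuration α to this ketone.

Step 17
Reactants: 29 dimethyl (13S)-8-oxo-17-norlabdane-15,18-dioate
Product: 30 dimethyl (13S)-labd-8(17)-ene-15,18-dioate
Conditions: Ph3PCH3Br, KOtBu, toluene, 80 °C
Reagents that add atoms: methyltriphenylphosphonium bromide, C[P+](c1ccccc1)(c1ccccc1)c1ccccc1.[Br-]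
Why: Wittig methylenation of the 8-ketone installs the exocyclic C8=C17 bond; the esters do not react, and any C9 epimerisation returns to the equatorial isomer.

Step 18
Reactants: 30 dimethyl (13S)-labd-8(17)-ene-15,18-dioate
Product: 31 (13S)-18-methoxy-18-oxolabd-8(17)-en-15-oic acid
Conditions: LiOH, THF/MeOH/H2O, rt; then 1 M HCl to pH 3
Reagents that add atoms: lithium hydroxide, [Li+].[OH-]
Why: Saponification should be selective for the unhindered side-chain ester, since the quaternary neopentyl C18 ester resists hydroxide at room temperature.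

Step 19
Reactants: 31 (13S)-18-methoxy-18-oxolabd-8(17)-en-15-oic acid
Product: 32 (13S)-18-hydroxylabd-8(17)-en-15-oic acid
Conditions: LiEt3BH (5 equiv), THF, 0 °C → rt; cold 1 M HCl work-up
Reagents that add atoms: none
Why: Lithium triethylborohydride reduces the hindered C18 ester to the primary alcohol, while the lithium carboxylate formed first and the exocyclic alkene are inert.

Step 20
Reactants: 32 (13S)-18-hydroxylabd-8(17)-en-15-oic acid
Product: 34 (13S)-18-acetoxylabd-8(17)-en-15-oic acid (target), via mixed acetic anhydride 33 (not isolated)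
Conditions: Ac2O, pyridine, 4-(dimethylamino)pyridine (cat.), CH2Cl2, rt; then H2O, NaHCO3, THF; acidify
Reagents that add atoms: acetic anhydride, CC(=O)OC(C)=O; water, O
Why: Acetylation of the primary neopentyl alcohol; the mixed anhydride formed at the carboxyl group is hydrolysed in the aqueous stage and no stereocentre is touched.

**Compound list**

1 | 2-methylcyclohex-2-en-1-one | CC1=CCCCC1=O | starting material
2 | (S)-2-methylcyclohex-2-en-1-ol | O[C@H]1CCCC=C1C | intermediate
3 | methyl 3-hydroxy-2-methylpropanoate (racemic) | COC(=O)C(C)CO | starting material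
4 | methyl 2-methyl-3-[(triethylsilyl)oxy]propanoate (racemic) | COC(=O)C(C)CO[Si](CC)(CC)CC | intermediate
5 | 2-methyl-3-[(triethylsilyl)oxy]propanoic acid (racemic) | OC(=O)C(C)CO[Si](CC)(CC)CC | intermediate
6 | (1S)-2-methylcyclohex-2-en-1-yl 2-methyl-3-[(triethylsilyl)oxy]propanoate | CC(CO[Si](CC)(CC)CC)C(=O)O[C@H]1CCCC=C1C | intermediate
7 | lithium enolate of 6, CH2OSiEt3 cis to the allylic oxygen (not isolated) | C/C(CO[Si](CC)(CC)CC)=C(\O[Li])O[C@H]1CCCC=C1C | intermediate
8 | trimethylsilyl ketene acetal of 6, same geometry (not isolated) | C/C(CO[Si](CC)(CC)CC)=C(\O[Si](C)(C)C)O[C@H]1CCCC=C1C | intermediate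
9 | trimethylsilyl (2S)-2-methyl-2-[(1R)-2-methylcyclohex-2-en-1-yl]-3-[(triethylsilyl)oxy]propanoate (not isolated) | C1CC[C@@H]([C@](C)(C(=O)O[Si](C)(C)C)CO[Si](CC)(CC)CC)C(C)=C1 | intermediate
10 | (2S)-3-hydroxy-2-methyl-2-[(1R)-2-methylcyclohex-2-en-1-yl]propanoic acid | C1CC[C@@H]([C@](C)(C(=O)O)CO)C(C)=C1 | intermediate
11 | methyl (2S)-3-hydroxy-2-methyl-2-[(1R)-2-methylcyclohex-2-en-1-yl]propanoate | C1CC[C@@H]([C@](C)(C(=O)OC)CO)C(C)=C1 | intermediate
12 | C9 alkylborane of 11, hydroxyl bound as borate, drawn as the bis-BH2 species (not isolated) | C1CC[C@@H]([C@](C)(C(=O)OC)COB)[C@@H](C)[C@@H]1B | intermediate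
13 | methyl (2S)-3-hydroxy-2-[(1R,2R,3R)-3-hydroxy-2-methylcyclohexyl]-2-methylpropanoate | C1CC[C@@H]([C@](C)(C(=O)OC)CO)[C@@H](C)[C@@H]1O | intermediate
14 | methyl (2S)-2-methyl-2-[(1R,2R)-2-methyl-3-oxocyclohexyl]-3-oxopropanoate | C1CC[C@@H]([C@](C)(C(=O)OC)C=O)[C@@H](C)C1=O | intermediate
15 | vinyltriphenylphosphonium bromide | C=C[P+](c1ccccc1)(c1ccccc1)c1ccccc1.[Br-] | starting material
16 | sodium C9–C10 enolate of 14 (not isolated) | C1CC[C@@H]([C@](C)(C(=O)OC)C=O)C(C)=C1O[Na] | intermediate
17 | C10 Michael adduct as triphenylphosphonium ylide, C1 trans to the C5 substituent (not isolated) | C1CC[C@@H]([C@](C)(C(=O)OC)C=O)[C@](C)(CC=P(c2ccccc2)(c2ccccc2)c2ccccc2)C1=O | intermediate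
18 | methyl (1R,4aS,8aR)-1,4a-dimethyl-5-oxo-1,4,4a,5,6,7,8,8a-octahydronaphthalene-1-carboxylate | O=C1CCC[C@H]2[C@](C)(C(=O)OC)C=CC[C@]12C | intermediate
19 | methyl (1R,4aS,8aR)-1,4a-dimethyl-5-oxodecahydronaphthalene-1-carboxylate | O=C1CCC[C@H]2[C@](C)(C(=O)OC)CCC[C@]12C | intermediate
20 | potassium C8–C9 enolate of 19 (not isolated) | [K]OC1=CCC[C@H]2[C@](C)(C(=O)OC)CCC[C@]12C | intermediate
21 | methyl (1R,4aS,8aR)-1,4a-dimethyl-5-{[(trifluoromethyl)sulfonyl]oxy}-1,2,3,4,4a,7,8,8a-octahydronaphthalene-1-carboxylate | O=S(=O)(OC1=CCC[C@H]2[C@](C)(C(=O)OC)CCC[C@]12C)C(F)(F)F | intermediate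
22 | (S)-5-methoxy-3-methyl-5-oxopentanoic acid | OC(=O)C[C@H](C)CC(=O)OC | starting material
23 | methyl (S)-5-hydroxy-3-methylpentanoate | OCC[C@H](C)CC(=O)OC | intermediate
24 | methyl (R)-5-iodo-3-methylpentanoate | ICC[C@H](C)CC(=O)OC | intermediate
25 | [(R)-5-methoxy-3-methyl-5-oxopentyl]zinc iodide (not isolated) | I[Zn]CC[C@H](C)CC(=O)OC | intermediate
26 | dimethyl (13S)-17-norlabd-8-ene-15,18-dioate | COC(=O)C[C@@H](C)CCC1=CCC[C@H]2[C@](C)(C(=O)OC)CCC[C@]12C | intermediate
27 | C8α alkylborane of 26, 9α-H, drawn as the monoalkylborane (not isolated) | B[C@@H]1CC[C@H]2[C@](C)(C(=O)OC)CCC[C@]2(C)[C@H]1CC[C@H](C)CC(=O)OC | intermediate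
28 | dimethyl (13S)-8α-hydroxy-17-norlabdane-15,18-dioate (5α-H, 9α-H, 10β-CH3) | O[C@@H]1CC[C@H]2[C@](C)(C(=O)OC)CCC[C@]2(C)[C@H]1CC[C@H](C)CC(=O)OC | intermediate
29 | dimethyl (13S)-8-oxo-17-norlabdane-15,18-dioate | O=C1CC[C@H]2[C@](C)(C(=O)OC)CCC[C@]2(C)[C@H]1CC[C@H](C)CC(=O)OC | intermediate
30 | dimethyl (13S)-labd-8(17)-ene-15,18-dioate | C=C1CC[C@H]2[C@](C)(C(=O)OC)CCC[C@]2(C)[C@H]1CC[C@H](C)CC(=O)OC | intermediate
31 | (13S)-18-methoxy-18-oxolabd-8(17)-en-15-oic acid | C=C1CC[C@H]2[C@](C)(C(=O)OC)CCC[C@]2(C)[C@H]1CC[C@H](C)CC(=O)O | intermediate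
32 | (13S)-18-hydroxylabd-8(17)-en-15-oic acid | C=C1CC[C@H]2[C@](C)(CO)CCC[C@]2(C)[C@H]1CC[C@H](C)CC(=O)O | intermediate
33 | mixed acetic anhydride of 18-acetoxy acid (not isolated) | C=C1CC[C@H]2[C@](C)(COC(C)=O)CCC[C@]2(C)[C@H]1CC[C@H](C)CC(=O)OC(C)=O | intermediate
34 | (13S)-18-acetoxylabd-8(17)-en-15-oic acid (5α-H, 9α-H, 10β-CH3, 4α-CH2OAc, 4β-CH3) | C=C1CC[C@H]2[C@](C)(COC(C)=O)CCC[C@]2(C)[C@H]1CC[C@H](C)CC(=O)O | target

**Count.** Total steps: 20. Longest linear sequence: 17 (steps 2–11 and 14–20).

**Steps most likely to fail**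

1. Step 5 (Ireland–Claisen). The tetrasubstituted enolate may form with poor geometric control, or the rearrangement may run through the chair-like instead of the boat-like array; either would deliver the wrong configuration at C4. β-Elimination of silanolate from the enolate is a further risk. Fallback, setting out from 2 and coming back at 10: 2 is heated with triethyl orthoacetate and catalytic propionic acid (Johnson–Claisen rearrangement, same suprafacial transfer to C5) to give ethyl 2-[(1S)-2-methylcyclohex-2-en-1-yl]acetate F1. Saponification (LiOH, THF/H2O) gives 2-[(1S)-2-methylcyclohex-2-en-1-yl]acetic acid F2, and iodolactonisation (I2, KI, NaHCO3) should give the cis-fused iodolactone F3, with the lactone oxygen on C10 and iodine on C9. Its lithium enolate (LiN(iPr)2, −78 °C) is hydroxymethylated with gaseous formaldehyde to the α-(hydroxymethyl) lactone F4. The dianion of F4 (LiN(iPr)2, 2.2 equiv) is methylated with MeI on the convex face of the bicycle, which should give the quaternary lactone F5 with the C4 configuration of 10. Zn in acetic acid then eliminates iodide and carboxylate across C9–C10 and returns 10.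

2. Step 9 (key annulation). The Michael addition may occur at C8 instead of C10, the base may cleave the α-formyl ester by deformylation, or the C8 enolate may be held up in an aldol closure onto the aldehyde. Fallback, setting out from 14 and coming back at 18: Ph3P=CH2 (1 equiv, THF, −78 °C) should methylenate only the aldehyde and give methyl (2R)-2-methyl-2-[(1R,2R)-2-methyl-3-oxocyclohexyl]but-3-enoate F6. The thermodynamic potassium enolate (KH, THF) is allylated with allyl bromide at C10, anti to the C5 substituent, to give methyl (2R)-2-methyl-2-[(1R,2S)-2-methyl-3-oxo-2-(prop-2-en-1-yl)cyclohexyl]but-3-enoate F7. Ring-closing metathesis with the second-generation Grubbs catalyst (CH2Cl2, 40 °C) closes C2=C3 and gives 18.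

3. Step 15 (hydroboration of the hindered C8=C9 alkene). Addition may be slow enough for borane to start reducing the side-chain ester, or facial selectivity may be incomplete.

**Further compounds**

F1 | step 5 | ethyl 2-[(1S)-2-methylcyclohex-2-en-1-yl]acetate | C1CC[C@@H](CC(=O)OCC)C(C)=C1
F2 | step 5 | 2-[(1S)-2-methylcyclohex-2-en-1-yl]acetic acid | C1CC[C@@H](CC(=O)O)C(C)=C1
F3 | step 5 | cis-fused iodolactone, 7-iodo-7a-methylhexahydro-1-benzofuran-2(3H)-one (lactone O on C10 cis to the C5–C4 bond, I on C9 trans to that O) | O=C1C[C@@H]2CCC[C@@H](I)[C@]2(C)O1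
F4 | step 5 | 3-(hydroxymethyl) derivative of F3 (both C4 epimers) | O=C1C(CO)[C@@H]2CCC[C@@H](I)[C@]2(C)O1
F5 | step 5 | 3-(hydroxymethyl)-3-methyl derivative of F3 (CH3 on the convex face) | O=C1[C@](C)(CO)[C@@H]2CCC[C@@H](I)[C@]2(C)O1
F6 | step 9 | methyl (2R)-2-methyl-2-[(1R,2R)-2-methyl-3-oxocyclohexyl]but-3-enoate | C1CC[C@@H]([C@](C)(C(=O)OC)C=C)[C@@H](C)C1=O
F7 | step 9 | methyl (2R)-2-methyl-2-[(1R,2S)-2-methyl-3-oxo-2-(prop-2-en-1-yl)cyclohexyl]but-3-enoate | C1CC[C@@H]([C@](C)(C(=O)OC)C=C)[C@](C)(CC=C)C1=O
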